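## Retrosynthetic overview

1. Daphnodorin C (20) comes from its penta-O-benzyl ether 19 by hydrogenolysis.
2. The spiro C–C(=O) bond and the adjacent C–H are made together by an NHC-catalysed dearomatising syn-hydroacylation of the 3-(2-formylaryloxy)-2-arylbenzofuran 18. This closes the benzofuranone last and sets both new stereocentres.
3. 18 comes from SNAr O-arylation of the enol of furochromanone 14 with fluoro-aldehyde 17.
4. 14 comes from Parham cyclisation of the 8-bromoflavan 13, whose O7 already carries the ArCH–C(O)N(OMe)Me unit.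
5. The (2S)-flavan comes from Rh-catalysed asymmetric 1,4-arylation of a 7-O-differentiated 5,7-dihydroxychromone, then C4 deoxygenation. Ring order: pyran (flavan C2) → furanone → benzofuran → spiro-benzofuranone/dihydrofuran.

Assumptions:
- The antipode of the Rh ligand (step 5) and of the triazolium catalyst (step 11) is chosen empirically to give the configurations drawn; both antipodes are available.
- Bromo-amide 5 is used racemic. The side-chain CH it introduces is carried as a ~1:1 epimer mixture (no stereo label in the SMILES) and becomes sp2 in 18, so it needs no control.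
- This route is a proposal built on reaction precedent by analogy; it has not been run, and step 11 in particular is an extrapolation.

## Route

**Step 1**
Reactants: 1 4-(benzyloxy)phenylacetic acid; 2 N,O-dimethylhydroxylamine hydrochloride
Product: 3 2-[4-(benzyloxy)phenyl]-N-methoxy-N-methylacetamide
Conditions: CDI, CH2Cl2, rt; then 2, rt
Reagents that add atoms: N,O-dimethylhydroxylamine (HCl salt), CNOC.Cl
Why: Standard acyl-imidazole amidation gives the Weinreb amide that later serves as the internal acylating group.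

**Step 2**
Reactants: 3; 4 N-bromosuccinimide
Product: 5 (±)-2-bromo-2-[4-(benzyloxy)phenyl]-N-methoxy-N-methylacetamide
Conditions: LiHMDS, THF, −78 °C; then NBS, −78 °C
Reagents that add atoms: NBS, O=C1CCC(=O)N1Br
Why: Electrophilic bromination of the amide enolate is α-selective and avoids radical attack on the O-benzyl CH2; the product is racemic by design.

**Step 3**
Reactants: 6 5,7-dihydroxychromone; 5
Product: 7 (±)-2-[4-(benzyloxy)phenyl]-2-[(5-hydroxy-4-oxo-4H-chromen-7-yl)oxy]-N-methoxy-N-methylacetamide
Conditions: K2CO3 (1.1 equiv), DMF, rt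
Reagents that add atoms: 5, CON(C)C(=O)C(Br)c1ccc(OCc2ccccc2)cc1
Why: Williamson etherification occurs at the acidic 7-OH because the 5-OH is locked in a hydrogen bond to C4=O, which differentiates O7 from O5 for the rest of the route.

**Step 4**
Reactants: 7; 8 benzyl bromide
Product: 9 (±)-2-{[5-(benzyloxy)-4-oxo-4H-chromen-7-yl]oxy}-2-[4-(benzyloxy)phenyl]-N-methoxy-N-methylacetamide
Conditions: BnBr, Cs2CO3, DMF, 50 °C
Reagents that add atoms: benzyl bromide, BrCc1ccccc1
Why: Williamson benzylation of the chelated 5-OH under forcing conditions; carbonate is too weak to enolise the amide.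

**Step 5**
Reactants: 9; 10 4-(benzyloxy)phenylboronic acid
Product: 11 2-{[(2S)-5-(benzyloxy)-2-[4-(benzyloxy)phenyl]-4-oxochroman-7-yl]oxy}-2-[4-(benzyloxy)phenyl]-N-methoxy-N-methylacetamide (side-chain epimers)
Conditions: [Rh(OH)(cod)]2 (3 mol %), electron-poor chiral bisphosphine (MeO-F12-BIPHEP type, antipode giving 2S), toluene/H2O, 40 °C
Reagents that add atoms: 4-(benzyloxy)phenylboronic acid, OB(O)c1ccc(OCc2ccccc2)cc1
Why: Hayashi–Miyaura asymmetric 1,4-addition to the chromone sets the flavan C2 centre as (S) under ligand control.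

**Step 6**
Reactants: 11
Product: 12 2-{[(2S)-5-(benzyloxy)-2-[4-(benzyloxy)phenyl]chroman-7-yl]oxy}-2-[4-(benzyloxy)phenyl]-N-methoxy-N-methylacetamide
Conditions: NaBH4, THF/MeOH, 0 °C to rt; crude flavan-4-ol then Et3SiH, BF3·OEt2, CH2Cl2, −78 °C (telescoped, one purification)
Reagents that add atoms: none
Why: Ketone reduction then ionic hydrogenation through the 5,7-dioxygen-stabilised C4 benzylic cation removes the C4 oxygen at low temperature without ionising the C2–O1 bond, so (2S) is retained.

**Step 7**
Reactants: 12; 4 N-bromosuccinimide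
Product: 13 2-{[(2S)-5-(benzyloxy)-2-[4-(benzyloxy)phenyl]-8-bromochroman-7-yl]oxy}-2-[4-(benzyloxy)phenyl]-N-methoxy-N-methylacetamide
Conditions: NBS (1.0 equiv), CH2Cl2, −78 to −20 °C, dark
Reagents that add atoms: NBS, O=C1CCC(=O)N1Br
Why: Electrophilic aromatic bromination of 5,7-di-O-alkyl flavans goes to C8, the less hindered position flanked by the tied-back pyran oxygen, rather than C6.

**Step 8**
Reactants: 13
Product: 14 (2S)-5-(benzyloxy)-2,8-bis[4-(benzyloxy)phenyl]-3,4-dihydro-2H-furo[2,3-h]chromen-9(8H)-one (C8 epimers, keto/enol)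
Conditions: t-BuLi (2.1 equiv), THF, −100 to −78 °C; aq NH4Cl; handle under Ar
Reagents that add atoms: none
Why: Parham cycliacylation: Br/Li exchange at C8 outruns deprotonation, and the aryllithium closes 5-exo onto the Weinreb amide to give the furanone ring regiospecifically on O7/C8.

**Step 9**
Reactants: 15 2,4,6-trifluorobenzaldehyde; 16 benzyl alcohol
Product: 17 2,4-bis(benzyloxy)-6-fluorobenzaldehyde
Conditions: BnOH (2.05 equiv), K2CO3, DMF, 50 °C; chromatography to remove the minor 2,6-isomer
Reagents that add atoms: benzyl alcohol, OCc1ccccc1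
Why: Double SNAr on the aldehyde-activated ring; the first two fluorides (para then ortho, or the reverse) give the same product, and the third is deactivated by the two new alkoxy donors.

**Step 10**
Reactants: 14; 17
Product: 18 2-{[(2S)-5-(benzyloxy)-2,8-bis[4-(benzyloxy)phenyl]-3,4-dihydro-2H-furo[2,3-h]chromen-9-yl]oxy}-4,6-bis(benzyloxy)benzaldehyde
Conditions: Cs2CO3, degassed DMSO, 70 °C, Ar
Reagents that add atoms: 17, O=Cc1c(F)cc(OCc2ccccc2)cc1OCc1ccccc1
Why: SNAr of the 3-hydroxybenzofuran enolate on the ortho-fluoro aldehyde; O-arylation is favoured because C8 is hindered and the product is an aromatic 2-arylbenzofuran, which also erases the uncontrolled CH centre.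

**Step 11**
Reactants: 18
Product: 19 penta-O-benzyl daphnodorin C: (2S,2'S,8'S)-4,5',6-tris(benzyloxy)-2',8'-bis[4-(benzyloxy)phenyl]-3',4'-dihydro-2'H,3H,8'H-spiro[1-benzofuran-2,9'-furo[2,3-h]chromen]-3-one
Conditions: chiral aminoindanol-derived N-mesityl triazolium chloride (20 mol %), DBU (20 mol %), 1,4-dioxane, 80–100 °C, Ar
Reagents that add atoms: none
Why: Intramolecular NHC-catalysed dearomatising hydroacylation: the Breslow intermediate adds 5-exo to benzofuran C3 with concerted O–H to C2 proton transfer, so acyl and H arrive on the same face (H cis to C=O, aryl cis to the benzofuranone oxygen, as in the target), and the chiral carbene selects the face giving the (S)-spiro and (S)-CH centres.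

**Step 12**
Reactants: 19
Product: 20 daphnodorin C
Conditions: H2 (1 atm), 20% Pd(OH)2/C, THF/MeOH, rt; stop at full O-debenzylation; neutral work-up
Reagents that add atoms: none
Why: Hydrogenolysis of the five aryl benzyl ethers under neutral conditions; by analogy with benzylated catechins, the cyclic benzylic ethers and the non-enolisable spiro ketone should survive, and no stereocentre is touched.

## Compound list

1 | 4-(benzyloxy)phenylacetic acid | OC(=O)Cc1ccc(OCc2ccccc2)cc1 | starting material
2 | N,O-dimethylhydroxylamine hydrochloride | CNOC.Cl | starting material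
3 | 2-[4-(benzyloxy)phenyl]-N-methoxy-N-methylacetamide | CON(C)C(=O)Cc1ccc(OCc2ccccc2)cc1 | intermediate
4 | N-bromosuccinimide | O=C1CCC(=O)N1Br | starting material
5 | (±)-2-bromo-2-[4-(benzyloxy)phenyl]-N-methoxy-N-methylacetamide | CON(C)C(=O)C(Br)c1ccc(OCc2ccccc2)cc1 | intermediate
6 | 5,7-dihydroxychromone | O=c1ccoc2cc(O)cc(O)c12 | starting material
7 | (±)-7-O-[aryl(Weinreb-carbamoyl)methyl]-5-hydroxychromone | O=c1ccoc2cc(OC(C(=O)N(C)OC)c3ccc(OCc4ccccc4)cc3)cc(O)c12 | intermediate
8 | benzyl bromide | BrCc1ccccc1 | starting material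
9 | (±)-5-O-benzyl-7-O-[aryl(Weinreb-carbamoyl)methyl]chromone | O=c1ccoc2cc(OC(C(=O)N(C)OC)c3ccc(OCc4ccccc4)cc3)cc(OCc3ccccc3)c12 | intermediate
10 | 4-(benzyloxy)phenylboronic acid | OB(O)c1ccc(OCc2ccccc2)cc1 | starting material
11 | (2S)-flavanone, side-chain epimers | O=C1C[C@@H](c2ccc(OCc3ccccc3)cc2)Oc2cc(OC(C(=O)N(C)OC)c3ccc(OCc4ccccc4)cc3)cc(OCc3ccccc3)c12 | intermediate
12 | (2S)-flavan, side-chain epimers | O(Cc1ccccc1)c1cc(OC(C(=O)N(C)OC)c2ccc(OCc3ccccc3)cc2)cc2O[C@H](c3ccc(OCc4ccccc4)cc3)CCc12 | intermediate
13 | (2S)-8-bromoflavan, side-chain epimers | O(Cc1ccccc1)c1cc(OC(C(=O)N(C)OC)c2ccc(OCc3ccccc3)cc2)c(Br)c2O[C@H](c3ccc(OCc4ccccc4)cc3)CCc12 | intermediate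
14 | (2S)-5-(benzyloxy)-2,8-bis[4-(benzyloxy)phenyl]-3,4-dihydro-2H-furo[2,3-h]chromen-9(8H)-one (C8 unspecified) | O(Cc1ccccc1)c1cc2OC(c3ccc(OCc4ccccc4)cc3)C(=O)c2c2O[C@H](c3ccc(OCc4ccccc4)cc3)CCc12 | intermediate
15 | 2,4,6-trifluorobenzaldehyde | O=Cc1c(F)cc(F)cc1F | starting material
16 | benzyl alcohol | OCc1ccccc1 | starting material
17 | 2,4-bis(benzyloxy)-6-fluorobenzaldehyde | O=Cc1c(F)cc(OCc2ccccc2)cc1OCc1ccccc1 | intermediate
18 | (2S)-3-(2-formyl-3,5-dibenzyloxyphenoxy)-2-arylbenzofuran fused to the flavan | O(Cc1ccccc1)c1cc2oc(-c3ccc(OCc4ccccc4)cc3)c(Oc3cc(OCc4ccccc4)cc(OCc4ccccc4)c3C=O)c2c2O[C@H](c3ccc(OCc4ccccc4)cc3)CCc12 | intermediate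
19 | penta-O-benzyl daphnodorin C (S spiro, S ArCH–O, 2S flavan) | O=C1c2c(OCc3ccccc3)cc(OCc3ccccc3)cc2O[C@]12c1c(cc(OCc3ccccc3)c3c1O[C@H](c1ccc(OCc4ccccc4)cc1)CC3)O[C@H]2c1ccc(OCc3ccccc3)cc1 | intermediate
20 | daphnodorin C | O=C1c2c(O)cc(O)cc2O[C@]12c1c(cc(O)c3c1O[C@H](c1ccc(O)cc1)CC3)O[C@H]2c1ccc(O)cc1 | target

## Summary

Total steps: 12 (step 6 is a telescoped two-stage operation).
Longest linear sequence: 11 steps (1 → 3 → 5 → 7 → 9 → 11 → 12 → 13 → 14 → 18 → 19 → 20).

Three steps most likely to fail:

1. **Step 11 (NHC hydroacylation).** The aldehyde is di-ortho-substituted, the alkene is tetrasubstituted, and 6-endo attack at C2 could compete. Fallback: change to a cationic, stepwise closure. Pinnick-oxidise 18 to the acid, run a TFAA-mediated dearomative ipso-acylation at benzofuran C3 (giving the O7/aryl-stabilised C2 oxocarbenium or its hemiketal), then reduce with Et3SiH/BF3·OEt2. Spiro control is lost; the (2S)-flavan makes the spiro epimers diastereomers, so they are separated by preparative HPLC.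
2. **Step 10 (O- versus C-arylation of an air-sensitive, hindered enolate).** Fallback: reverse the polarity. Convert 14 to its enol triflate (PhNTf2, base) and form the diaryl ether by Pd-catalysed C–O coupling (bulky biarylphosphine) with 2-hydroxy-4,6-bis(benzyloxy)benzaldehyde, protected as its acetal if needed.
3. **Step 8 (Parham cyclisation; competing proton transfer from the acidic ArCH).** Fallback: drop the bromination/lithiation pair. Use the tert-butyl ester analogue of 5, cleave it to the acid after step 6, and close the furanone by intramolecular Friedel–Crafts acylation ((COCl)2, then SnCl4, −78 °C) on the unbrominated flavan, relying on the intrinsic C8 preference and removing any C6 isomer.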